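The cyclohexane ring is disconnected between C4 (CHBr) and C5 (CMeCl) of the target. This vicinal bromo/chloro pair is the imprint of a trisubstituted C4=C5 ring alkene. Ring-closing metathesis of an acyclic tetraene, whose allyl and 2-methylallyl arms flank the lone stereocentre C2, therefore forms the carbocycle in one operation and leaves the 1-methylidene group and the (E)-chlorovinyl arm untouched. The new alkene then relays all further stereochemistry: reagent-controlled epoxidation, invertive chloride opening at C5, invertive bromide displacement at C4 (cis Br/Cl) and Markovnikov radical hydrobromination at C1. C2 itself comes from an oxazolidinone-directed enolate allylation.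

Key step: step 8

Remark: locants C1–C6 in the text are those of the target name (C1 = CMeBr, C2 = CH bearing the chlorovinyl group, C3 = CH2, C4 = CHBr, C5 = CMeCl, C6 = CH2); compounds 1, 2, 6 and 9 are assumed to be catalogue items.

Step 1
Reactants: 1 3-chloro-2-(chloromethyl)prop-1-ene; 2 isopropenylmagnesium bromide (prop-1-en-2-ylmagnesium bromide)
Product: 3 2-(chloromethyl)-4-methylpenta-1,4-diene
Conditions: 1 (3 equiv), CuI (cat.), THF, −30 → 0 °C
Reagents that add atoms: none
Why: Copper-catalysed allylic substitution of one C–Cl bond by the alkenyl Grignard reagent; the 2-substituted allyl unit is symmetric, so SN2 and SN2′ paths give the same product, and the excess of 1 limits double substitution.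

Step 2
Reactants: 3 2-(chloromethyl)-4-methylpenta-1,4-diene
Product: 5 5-methyl-3-methylidenehex-5-enoic acid, via allylic Grignard reagent 4 (not isolated)
Conditions: Mg, THF, 0 °C (slow addition); CO2, −40 °C; aq. HCl
Reagents that add atoms: carbon dioxide, O=C=O
Why: Grignard formation and carboxylation; both termini of the symmetric allylmagnesium species are equivalent, so a single β,γ-unsaturated acid should result.

Step 3
Reactants: 5 5-methyl-3-methylidenehex-5-enoic acid; 6 (4R)-4-benzyl-1,3-oxazolidin-2-one
Product: 8 (4R)-4-benzyl-3-(5-methyl-3-methylidenehex-5-enoyl)-1,3-oxazolidin-2-one, via mixed pivalic anhydride 7 (not isolated)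
Conditions: t-BuCOCl, Et3N, THF, −20 °C; then 6, LiCl, −20 °C → rt
Reagents that add atoms: none
Why: N-acylation of the oxazolidinone through the mixed anhydride, mild enough to keep the double bond out of conjugation.

Step 4
Reactants: 8 (4R)-4-benzyl-3-(5-methyl-3-methylidenehex-5-enoyl)-1,3-oxazolidin-2-one; 9 allyl iodide (3-iodoprop-1-ene)
Product: 11 (4R)-4-benzyl-3-[(2R)-5-methyl-3-methylidene-2-(prop-2-en-1-yl)hex-5-enoyl]-1,3-oxazolidin-2-one, via sodium Z-dienolate 10 (not isolated)
Conditions: NaN(SiMe3)2, THF, −78 °C; then 9, −78 → −45 °C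
Reagents that add atoms: none
Why: Evans asymmetric alkylation: the chelated Z-dienolate should react at its α-carbon on the face away from the benzyl group of the (4R)-auxiliary, which sets the future C2 stereocentre.

Step 5
Reactants: 11 (4R)-4-benzyl-3-[(2R)-5-methyl-3-methylidene-2-(prop-2-en-1-yl)hex-5-enoyl]-1,3-oxazolidin-2-one
Product: 12 (2R)-5-methyl-3-methylidene-2-(prop-2-en-1-yl)hex-5-en-1-ol
Conditions: LiBH4, H2O (1 equiv), Et2O, 0 °C
Reagents that add atoms: none
Why: Reductive removal of the auxiliary by hydride gives the primary alcohol without enolising the α-stereocentre or touching the alkenes.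

Step 6
Reactants: 12 (2R)-5-methyl-3-methylidene-2-(prop-2-en-1-yl)hex-5-en-1-ol
Product: 13 (2R)-5-methyl-3-methylidene-2-(prop-2-en-1-yl)hex-5-enal
Conditions: Dess–Martin periodinane, NaHCO3, CH2Cl2, 0 °C; used at once without chromatography
Reagents that add atoms: none
Why: Dess–Martin oxidation under buffered, base-free conditions should deliver the α-branched β,γ-unsaturated aldehyde without enolisation.

Step 7
Reactants: 13 (2R)-5-methyl-3-methylidene-2-(prop-2-en-1-yl)hex-5-enal
Product: 14 (5S)-5-[(E)-2-chloroethenyl]-2-methyl-4-methylideneocta-1,7-diene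
Conditions: CrCl2, CHCl3, THF, 65 °C
Reagents that add atoms: chloroform, ClC(Cl)Cl
Why: Takai olefination: the geminal dichromium species from CHCl3 adds to the aldehyde and eliminates in an anti sense to give the (E)-chloroalkene (the descriptor changes to S only because the priorities change).

Step 8
Reactants: 14 (5S)-5-[(E)-2-chloroethenyl]-2-methyl-4-methylideneocta-1,7-diene
Product: 15 (4S)-4-[(E)-2-chloroethenyl]-1-methyl-5-methylidenecyclohex-1-ene
Conditions: second-generation Hoveyda–Grubbs catalyst (5 mol %), 1,4-benzoquinone (10 mol %), CH2Cl2 (5 mM), 40 °C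
Reagents that add atoms: none
Why: The ruthenium alkylidene loads at the monosubstituted allyl terminus, undergoes intramolecular [2+2] cycloaddition with the 1,1-disubstituted 2-methylallyl alkene and cycloreverts with loss of ethene (Chauvin mechanism), joining the two former alkene carbons as C4=C5. The closest known reaction type is ring-closing metathesis of 1,7-dienes with one 1,1-disubstituted terminus to trisubstituted cyclohexenes. The six-membered carbocycle is closed by metathesis between two terminal alkenes, with the new double bond inside the ring. No stereocentre is created; C2 is remote from the reacting carbons and is carried through unchanged. The step needs site selectivity among four alkenes: closure onto the 4-methylidene or the chlorovinyl group of 14 would give cyclobutenes, and the electron-poor internal chloroalkene engages the catalyst slowly, so only the allyl/2-methylallyl pair is productive. High dilution and benzoquinone should suppress oligomerisation and migration of the skipped double bonds.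

Step 9
Reactants: 15 (4S)-4-[(E)-2-chloroethenyl]-1-methyl-5-methylidenecyclohex-1-ene
Product: 16 (1S,4S,6R)-4-[(E)-2-chloroethenyl]-1-methyl-3-methylidene-7-oxabicyclo[4.1.0]heptane
Conditions: D-fructose-derived Shi ketone (30 mol %), KHSO5 (as its triple salt with KHSO4 and K2SO4), K2CO3, Bu4NHSO4, MeCN–(MeO)2CH2–aq. buffer (pH 10.5), 0 °C
Reagents that add atoms: potassium peroxymonosulfate, [K+].[O-]S(=O)(=O)OO
Why: Shi epoxidation: the chiral dioxirane should attack the electron-rich trisubstituted ring alkene in preference to the 1,1-disubstituted and chloro-substituted alkenes and, by the spiro transition-state model for trisubstituted alkenes, deliver oxygen to the ring face opposite the chlorovinyl group.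

Step 10
Reactants: 16 (1S,4S,6R)-4-[(E)-2-chloroethenyl]-1-methyl-3-methylidene-7-oxabicyclo[4.1.0]heptane
Product: 17 (1R,2R,5S)-2-chloro-5-[(E)-2-chloroethenyl]-2-methyl-4-methylidenecyclohexan-1-ol
Conditions: HCl (1 M in Et2O, 1.05 equiv), CH2Cl2, −78 °C
Reagents that add atoms: hydrogen chloride, Cl
Why: Acid-mediated epoxide opening: chloride should attack the tertiary carbon C5 with inversion in a trans-diaxial (Fürst–Plattner) sense, placing Cl cis to the chlorovinyl group and leaving an axial hydroxyl at C4 trans to it.

Step 11
Reactants: 17 (1R,2R,5S)-2-chloro-5-[(E)-2-chloroethenyl]-2-methyl-4-methylidenecyclohexan-1-ol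
Product: 19 (1R,2S,4S)-2-bromo-1-chloro-4-[(E)-2-chloroethenyl]-1-methyl-5-methylidenecyclohexane, via secondary triflate 18 (not isolated)
Conditions: Tf2O, 2,6-lutidine, CH2Cl2, −78 °C; then Bu4NBr (1.2 equiv), −78 → 0 °C
Reagents that add atoms: tetrabutylammonium bromide, CCCC[N+](CCCC)(CCCC)CCCC.[Br-]
Why: SN2 displacement of the axial secondary triflate by bromide with Walden inversion should place Br at C4 cis to the C5 chlorine, the β-chlorine retarding ionisation and so favouring the bimolecular path.

Step 12
Reactants: 19 (1R,2S,4S)-2-bromo-1-chloro-4-[(E)-2-chloroethenyl]-1-methyl-5-methylidenecyclohexane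
Product: 20 (1R,2S,4S,5R)-1,4-dibromo-5-chloro-2-[(E)-2-chloroethenyl]-1,5-dimethylcyclohexane
Conditions: Co(acac)2 (25 mol %), t-BuOOH (25 mol %), Et3SiH, TsBr, n-PrOH–CH2Cl2, 0 °C → rt
Reagents that add atoms: p-toluenesulfonyl bromide, Cc1ccc(cc1)S(=O)(=O)Br
Why: Cobalt-hydride hydrogen-atom transfer (Mukaiyama-type Markovnikov hydrobromination) gives the tertiary C1 radical, which should take bromine from TsBr on the face opposite the 1,3-related axial C5 chlorine, so that Br ends trans to the chlorovinyl group and the new methyl is axial.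

Compound list
1 | 3-chloro-2-(chloromethyl)prop-1-ene | ClCC(=C)CCl | starting material
2 | isopropenylmagnesium bromide | CC(=C)[Mg]Br | starting material
3 | 2-(chloromethyl)-4-methylpenta-1,4-diene | ClCC(=C)CC(C)=C | intermediate
4 | (4-methyl-2-methylidenepent-4-en-1-yl)magnesium chloride (not isolated) | CC(=C)CC(=C)C[Mg]Cl | intermediate
5 | 5-methyl-3-methylidenehex-5-enoic acid | CC(=C)CC(=C)CC(=O)O | intermediate
6 | (4R)-4-benzyl-1,3-oxazolidin-2-one | O=C1N[C@H](Cc2ccccc2)CO1 | starting material
7 | 2,2-dimethylpropanoic 5-methyl-3-methylidenehex-5-enoic anhydride (not isolated) | CC(=C)CC(=C)CC(=O)OC(=O)C(C)(C)C | intermediate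
8 | (4R)-4-benzyl-3-(5-methyl-3-methylidenehex-5-enoyl)-1,3-oxazolidin-2-one | CC(=C)CC(=C)CC(=O)N1[C@H](Cc2ccccc2)COC1=O | intermediate
9 | allyl iodide (3-iodoprop-1-ene) | C=CCI | starting material
10 | sodium (1Z)-1-[(4R)-4-benzyl-2-oxo-1,3-oxazolidin-3-yl]-5-methyl-3-methylidenehexa-1,5-dien-1-olate (not isolated) | [Na+].[O-]/C(=C\C(=C)CC(C)=C)N1[C@H](Cc2ccccc2)COC1=O | intermediate
11 | (4R)-4-benzyl-3-[(2R)-5-methyl-3-methylidene-2-(prop-2-en-1-yl)hex-5-enoyl]-1,3-oxazolidin-2-one | CC(=C)CC(=C)[C@@H](CC=C)C(=O)N1[C@H](Cc2ccccc2)COC1=O | intermediate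
12 | (2R)-5-methyl-3-methylidene-2-(prop-2-en-1-yl)hex-5-en-1-ol | CC(=C)CC(=C)[C@H](CO)CC=C | intermediate
13 | (2R)-5-methyl-3-methylidene-2-(prop-2-en-1-yl)hex-5-enal | CC(=C)CC(=C)[C@H](C=O)CC=C | intermediate
14 | (5S)-5-[(E)-2-chloroethenyl]-2-methyl-4-methylideneocta-1,7-diene | CC(=C)CC(=C)[C@H](/C=C/Cl)CC=C | intermediate
15 | (4S)-4-[(E)-2-chloroethenyl]-1-methyl-5-methylidenecyclohex-1-ene | CC1=CC[C@@H](/C=C/Cl)C(=C)C1 | intermediate
16 | (1S,4S,6R)-4-[(E)-2-chloroethenyl]-1-methyl-3-methylidene-7-oxabicyclo[4.1.0]heptane | C[C@]12CC(=C)[C@H](/C=C/Cl)C[C@H]1O2 | intermediate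
17 | (1R,2R,5S)-2-chloro-5-[(E)-2-chloroethenyl]-2-methyl-4-methylidenecyclohexan-1-ol | C[C@@]1(Cl)CC(=C)[C@H](/C=C/Cl)C[C@H]1O | intermediate
18 | (1R,2R,5S)-2-chloro-5-[(E)-2-chloroethenyl]-2-methyl-4-methylidenecyclohexyl trifluoromethanesulfonate (not isolated) | C[C@@]1(Cl)CC(=C)[C@H](/C=C/Cl)C[C@H]1OS(=O)(=O)C(F)(F)F | intermediate
19 | (1R,2S,4S)-2-bromo-1-chloro-4-[(E)-2-chloroethenyl]-1-methyl-5-methylidenecyclohexane | C[C@@]1(Cl)CC(=C)[C@H](/C=C/Cl)C[C@@H]1Br | intermediate
20 | (1R,2S,4S,5R)-1,4-dibromo-5-chloro-2-[(E)-2-chloroethenyl]-1,5-dimethylcyclohexane | C[C@@]1(Cl)C[C@@](C)(Br)[C@H](/C=C/Cl)C[C@@H]1Br | target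

Total step count: 12. Longest linear sequence: 12 steps (1 → 20).

Steps most likely to fail

Step 11. Instead of direct displacement, the axial triflate may ionise with participation of the anti-periplanar chlorine (retention or chlorine migration) or lose triflic acid toward C3. The product may also epimerise at C4 by bromide–bromide exchange. The fallback avoids oxygen at C4 altogether and sets out from alkene 15. PhSeCl should add anti across C4=C5 under equilibrating conditions (CH2Cl2, −78 °C → rt) to give the Markovnikov adduct {[(1R,2R,5S)-2-chloro-5-[(E)-2-chloroethenyl]-2-methyl-4-methylidenecyclohexyl]selanyl}benzene F1, with Cl on C5 and PhSe on C4 trans to it. Br2 (1 equiv, CH2Cl2, −78 °C, then 2-methylbut-2-ene) should oxidise selenium faster than it adds to the exocyclic alkene. This gives the tetravalent selenium compound dibromo[(1R,2R,5S)-2-chloro-5-[(E)-2-chloroethenyl]-2-methyl-4-methylidenecyclohexyl]phenyl-λ4-selane F2, in which bromide displaces the selenium group at C4 with inversion. The sequence comes back to the route at 19.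

Step 12. Bromine-atom transfer to the planar C1 radical may show poor facial selectivity, and silyl or cobalt radicals may reductively cleave the vicinal C4–Br/C5–Cl pair. The fallback sets out from 19 and replaces the radical event by polar Markovnikov addition of anhydrous HBr (CH2Cl2, −78 °C). The tertiary C1 cation and bromide then collapse as an ion pair, again on the face not shielded by the axial C5 chlorine. It comes back to the route at 20, and no new compound is formed (F0).

Step 7. At 65 °C the α-branched β,γ-unsaturated aldehyde may enolise, which would erode the configuration of the future C2 or move the methylidene into conjugation before olefination. The fallback sets out from aldehyde 13 and uses the iodoform variant of the Takai olefination (CHI3, CrCl2, THF, 0 °C), which runs cold and should give (5S)-5-[(E)-2-iodoethenyl]-2-methyl-4-methylideneocta-1,7-diene F3. Iodine–lithium exchange (t-BuLi, 2 equiv, Et2O, −78 °C) then gives, with retention of alkene geometry, [(1E,3S)-6-methyl-4-methylidene-3-(prop-2-en-1-yl)hepta-1,6-dien-1-yl]lithium F4. Quenching with Cl3CCCl3 should give the (E)-chloroalkene, and the sequence comes back to the route at 14.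

Further compounds
F1 | step 11 | {[(1R,2R,5S)-2-chloro-5-[(E)-2-chloroethenyl]-2-methyl-4-methylidenecyclohexyl]selanyl}benzene | C[C@@]1(Cl)CC(=C)[C@H](/C=C/Cl)C[C@H]1[Se]c1ccccc1
F2 | step 11 | dibromo[(1R,2R,5S)-2-chloro-5-[(E)-2-chloroethenyl]-2-methyl-4-methylidenecyclohexyl]phenyl-λ4-selane | C[C@@]1(Cl)CC(=C)[C@H](/C=C/Cl)C[C@H]1[Se](Br)(Br)c1ccccc1
F0 | step 12 | none | none
F3 | step 7 | (5S)-5-[(E)-2-iodoethenyl]-2-methyl-4-methylideneocta-1,7-diene | CC(=C)CC(=C)[C@H](/C=C/I)CC=C
F4 | step 7 | [(1E,3S)-6-methyl-4-methylidene-3-(prop-2-en-1-yl)hepta-1,6-dien-1-yl]lithium | CC(=C)CC(=C)[C@H](/C=C/[Li])CC=C
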